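**Strategy.** The cyclohexane ring is cut between its tertiary carbinol carbon (C(OH)CH3) and the neighbouring ring CH2. Reading the ring sp2 carbon that carries the exocyclic C(CH3)CHO unit as the α-carbon of a 1-acetylcyclohexene puts the carbinol at the δ-position, a vinylogous aldol retron. One aminocatalytic operation joins tert-butyl acetoacetate to an acyclic 3-vinyl enone: Michael addition makes the bond to the future spiro carbon, and the resulting aminodiene closes the ring onto the acetoacetate ketone, setting two stereocentres. Enone reduction–triflation then fixes the exocyclic alkene geometry; allylation, a reductive aldol spiro-annulation and a Stille coupling complete the skeleton.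

Key step: step 4

Remark: the quinine-derived primary amine is assumed to shield the iminium face that leads to the configuration drawn for 9 at the ring CH bearing the silyloxypropyl chain; its quinidine-derived pseudo-enantiomer would be used if the sense of induction is the opposite. Relative configurations are given in words; absolute configurations are those of the SMILES in the compound list.

Step 1
Reactants: 1 4-[(tert-butyldimethylsilyl)oxy]butanal; 2 1-(triphenyl-λ5-phosphanylidene)propan-2-one
Product: 3 (3E)-7-[(tert-butyldimethylsilyl)oxy]hept-3-en-2-one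
Conditions: CH2Cl2, 40 °C
Reagents that add atoms: none
Why: Wittig olefination with a stabilised ylide should give the E-enone selectively.

Step 2
Reactants: 3 (3E)-7-[(tert-butyldimethylsilyl)oxy]hept-3-en-2-one
Product: 4 (3Z)-7-[(tert-butyldimethylsilyl)oxy]-3-iodohept-3-en-2-one
Conditions: I2, pyridine, 4-(dimethylamino)pyridine (cat.), CH2Cl2, rt
Reagents that add atoms: iodine ([I][I])
Why: α-Iodination of the enone by amine addition, enolate iodination and elimination (Baylis–Hillman-type α-halogenation) should place iodine on the α-carbon, cis to the chain.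

Step 3
Reactants: 4 (3Z)-7-[(tert-butyldimethylsilyl)oxy]-3-iodohept-3-en-2-one; 5 tributyl(ethenyl)stannane
Product: 6 (3E)-7-[(tert-butyldimethylsilyl)oxy]-3-ethenylhept-3-en-2-one (cross-conjugated dienone; chain trans to acetyl)
Conditions: Pd2(dba)3 (2.5 mol %), AsPh3, CuI, N-methylpyrrolidone, rt
Reagents that add atoms: none
Why: Stille coupling of the α-iodoenone proceeds with retention of the double-bond geometry and should give the 3-vinyl enone.

Step 4
Reactants: 6 (3E)-7-[(tert-butyldimethylsilyl)oxy]-3-ethenylhept-3-en-2-one; 7 tert-butyl 3-oxobutanoate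
Product: 9 tert-butyl (1R,2S,6S)-3-acetyl-6-hydroxy-6-methyl-2-{3-[(tert-butyldimethylsilyl)oxy]propyl}cyclohex-3-ene-1-carboxylate (ester, side chain and hydroxyl all cis), via open-chain Michael adduct 8 (not isolated)
Conditions: 9-amino-9-deoxy-epi-quinine (20 mol %), CF3CO2H (30 mol %), toluene, 40 °C
Reagents that add atoms: none
Why: Proposed new method: the primary amine condenses with the enone to an iminium ion, the enol of 7 adds to its β-carbon (the CH that carries the silyloxypropyl chain) on the face left open by the cinchona scaffold, and the 2-aminodiene so formed attacks the acetoacetate ketone through its terminal CH2 (vinylogous aldol), after which hydrolysis releases the conjugated enone and the catalyst. The closest known reaction types are the amine-catalysed Michael–aldol (Robinson-type) annulation of β-keto esters with enones and dienamine-mediated vinylogous aldol additions. The six-membered ring closes by a 6-exo-trig attack on the ketone with the diene terminus as nucleophile (6-enolendo). The CH stereocentre is set by the catalyst in the Michael step; the carbinol centre is set by the substrate, because allylic 1,3-strain with the exocyclic aminodiene holds the silyloxypropyl chain axial and the ketone methyl then takes the equatorial site, which puts OH cis to the chain; the ester-bearing carbon can epimerise before ring closure and is redefined in step 6. The step needs reaction through the vinylogous (γ) carbon: attack through the α-carbon would give a cyclobutane, and the alternative aldol through the acetyl methyl group gives an unconjugated ketol that can revert, so the conjugated product 9 should accumulate.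

Step 5
Reactants: 9 tert-butyl (1R,2S,6S)-3-acetyl-6-hydroxy-6-methyl-2-{3-[(tert-butyldimethylsilyl)oxy]propyl}cyclohex-3-ene-1-carboxylate
Product: 11 tert-butyl 2-hydroxy-2-methyl-6-{3-[(tert-butyldimethylsilyl)oxy]propyl}-5-[(Z)-1-(trifluoromethanesulfonyloxy)ethylidene]cyclohexane-1-carboxylate (ring stereocentres as in 9), via dilithium enolate alkoxide 10 (not isolated)
Conditions: Li (2.2 equiv), NH3(l)/THF, −78 °C; NH3 removed; PhNTf2, THF, −78 → 0 °C; aq. NH4Cl
Reagents that add atoms: N-phenylbis(trifluoromethanesulfonimide) (O=S(=O)(N(c1ccccc1)S(=O)(=O)C(F)(F)F)C(F)(F)F)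
Why: Birch-type reduction of the enone (β-protonation by the tertiary hydroxyl) should give the exocyclic enolate regiospecifically with the geometry of the preferred s-trans enone (oxygen on the side of the ring CH that bears the chain), and O-triflation of this lithium enolate fixes the tetrasubstituted Z-alkene.

Step 6
Reactants: 11 the Z-enol triflate; 12 3-bromoprop-1-ene
Product: 14 tert-butyl 1-allyl-2-methyl-2-(triethylsilyloxy)-6-{3-[(tert-butyldimethylsilyl)oxy]propyl}-5-[(Z)-1-(trifluoromethanesulfonyloxy)ethylidene]cyclohexane-1-carboxylate (allyl trans to the silyloxy group and to the side chain; ester cis to both), via lithium alkoxide of the allylated ester 13 (not isolated)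
Conditions: LiN(iPr)2 (3 equiv), THF/DMPU, −78 → −20 °C; 12, −78 → 0 °C; then Et3SiOTf, −78 → 0 °C
Reagents that add atoms: triethylsilyl trifluoromethanesulfonate (CC[Si](CC)(CC)OS(=O)(=O)C(F)(F)F)
Why: Fráter–Seebach alkylation of the β-hydroxy ester dianion should deliver the allyl group to the ring face anti to both the alkoxide and the axial silyloxypropyl chain, creating the quaternary (future spiro) carbon with the ester cis to oxygen and chain, after which the lithium alkoxide is silylated in the same flask.

Step 7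
Reactants: 14 the allylated enol triflate
Product: 15 methyl (2Z)-2-{3-allyl-3-(tert-butoxycarbonyl)-4-methyl-4-(triethylsilyloxy)-2-{3-[(tert-butyldimethylsilyl)oxy]propyl}cyclohexylidene}propanoate (ring stereocentres as in 14)
Conditions: Pd(OAc)2 (10 mol %), 1,3-bis(diphenylphosphino)propane, CO (1 atm), Et3N, MeOH/DMF, 60 °C
Reagents that add atoms: carbon monoxide ([C-]#[O+]); methanol (CO)
Why: Palladium-catalysed methoxycarbonylation of the enol triflate installs the future aldehyde carbon with retention of the alkene geometry.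

Step 8
Reactants: 15 the diester
Product: 16 (2Z)-2-{3-allyl-3-(hydroxymethyl)-4-methyl-4-(triethylsilyloxy)-2-{3-[(tert-butyldimethylsilyl)oxy]propyl}cyclohexylidene}propan-1-ol (ring stereocentres as in 14)
Conditions: LiAlH4, THF, 0 → 50 °C
Reagents that add atoms: none
Why: Hydride reduction converts the enoate (1,2-reduction) and the hindered tert-butyl ester into the two primary alcohols, while silyl ethers and alkenes are inert.

Step 9
Reactants: 16 the diol
Product: 17 the allylic mono(tert-butyldimethylsilyl) ether of 16 (neopentylic CH2OH free)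
Conditions: t-BuMe2SiCl (1.05 equiv), imidazole, CH2Cl2, −20 °C
Reagents that add atoms: tert-butyldimethylsilyl chloride (CC(C)(C)[Si](C)(C)Cl)
Why: Silylation should take place at the allylic primary hydroxyl, because the other one is neopentylic and flanked by the quaternary carbon and the silyloxy-bearing carbon.

Step 10
Reactants: 17 the mono-silyl ether
Product: 18 1-allyl-cyclohexane-1-carbaldehyde (CH2OH of 17 oxidised to CHO; all else unchanged)
Conditions: Dess–Martin periodinane, NaHCO3, CH2Cl2, 0 °C → rt
Reagents that add atoms: none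
Why: Dess–Martin oxidation of the remaining primary alcohol gives a non-enolisable aldehyde without touching alkenes or silyl ethers.

Step 11
Reactants: 18 the aldehyde; 19 but-3-en-2-one
Product: 20 enone aldehyde (the allyl group of 18 replaced by (2E)-4-oxopent-2-en-1-yl)
Conditions: second-generation Hoveyda–Grubbs catalyst (5 mol %), 19 (5 equiv), CH2Cl2, 40 °C
Reagents that add atoms: none
Why: Cross-metathesis of the terminal allyl group with the electron-poor vinyl ketone should give the E-enone, the tetrasubstituted alkene being inert.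

Step 12
Reactants: 20 the enone aldehyde
Product: 22 1-{1-hydroxy-6-methyl-6-(triethylsilyloxy)-10-{3-[(tert-butyldimethylsilyl)oxy]propyl}-9-[(Z)-1-[(tert-butyldimethylsilyl)oxy]propan-2-ylidene]spiro[4.5]decan-2-yl}ethan-1-one (hydroxyl and acetyl cis on the five-membered ring, both on the side of C-10), via copper enolate 21 (not isolated)
Conditions: [(Ph3P)CuH]6, toluene, −40 → 0 °C; aq. NH4Cl
Reagents that add atoms: none
Why: Copper hydride conjugate reduction followed by intramolecular aldol addition (reductive aldol cyclisation, 5-exo-trig) through a closed chair-like transition state of the Z-enolate should give the cis-β-hydroxy ketone, with the aldehyde oxygen turned toward the ring CH and away from the bulky silyloxy-bearing quaternary carbon, which sets both new centres of the cyclopentane.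

Step 13
Reactants: 22 the spiro ketol
Product: 23 the triethylsilyl ether of 22 at the secondary hydroxyl
Conditions: Et3SiOTf, 2,6-lutidine, CH2Cl2, −78 °C
Reagents that add atoms: triethylsilyl trifluoromethanesulfonate (CC[Si](CC)(CC)OS(=O)(=O)C(F)(F)F)
Why: Silylation of the hindered secondary alcohol blocks retro-aldol cleavage in the following enolisation.

Step 14
Reactants: 23 the silylated methyl ketone
Product: 25 1-(spiro[4.5]decan-2-yl)ethenyl trifluoromethanesulfonate (acetyl of 23 converted into CH2=C(OTf)–), via potassium enolate 24 (not isolated)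
Conditions: KN(SiMe3)2, THF, −78 °C; PhNTf2, −78 → −20 °C
Reagents that add atoms: N-phenylbis(trifluoromethanesulfonimide) (O=S(=O)(N(c1ccccc1)S(=O)(=O)C(F)(F)F)C(F)(F)F)
Why: Kinetic deprotonation occurs at the methyl group and O-triflation of the enolate gives the 1,1-disubstituted enol triflate without disturbing the adjacent stereocentre.

Step 15
Reactants: 26 5-bromo-2-methylpent-2-ene; 27 prop-2-yn-1-ol
Product: 30 (2Z)-3-iodo-2-(4-methylpent-3-en-1-yl)prop-2-en-1-ol, via homoprenylmagnesium bromide 28 (not isolated), via alkenylmagnesium chelate 29 (not isolated)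
Conditions: Mg, THF; 27 (0.4 equiv), CuI (10 mol %), THF, −10 °C → rt; I2, −78 °C → rt
Reagents that add atoms: iodine ([I][I])
Why: Copper-catalysed anti-carbomagnesiation of the propargylic alkoxide gives a five-membered chelated alkenylmagnesium species, and its iodinolysis with retention should give the iodide with iodine cis to the hydroxymethyl group.

Step 16
Reactants: 30 the Z-iodo alcohol; 31 (E)-1,2-bis(tributylstannyl)ethene
Product: 32 (2Z,4E)-2-(4-methylpent-3-en-1-yl)-5-(tributylstannyl)penta-2,4-dien-1-ol
Conditions: PdCl2(MeCN)2 (5 mol %), 31 (3 equiv), DMF, rt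
Reagents that add atoms: none
Why: Stille mono-coupling with an excess of the distannane retains both alkene geometries and should give the dienylstannane.

Step 17
Reactants: 25 the enol triflate; 32 the dienylstannane
Product: 33 silyl-protected trienol (triflate of 25 replaced by the (1E,3Z)-4-(hydroxymethyl)-8-methylnona-1,3,7-trien-1-yl group)
Conditions: Pd(PPh3)4 (10 mol %), LiCl, CuCl, DMSO, 60 °C
Reagents that add atoms: none
Why: Copper-accelerated Stille coupling of the enol triflate with the dienylstannane forms the 2-substituted triene with retention of all alkene geometries.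

Step 18
Reactants: 33 the trienol
Product: 34 the acetate of 33
Conditions: Ac2O, pyridine, 4-(dimethylamino)pyridine (cat.), CH2Cl2, 0 °C
Reagents that add atoms: acetic anhydride (CC(=O)OC(C)=O)
Why: The primary allylic hydroxyl of the side chain is the only free hydroxyl, so acylation is unambiguous.

Step 19
Reactants: 34 the fully protected acetate
Product: 35 tetraol (all four silyl ethers removed; allylic alcohol in place of the aldehyde of the target)
Conditions: HF·pyridine, pyridine, THF, 0 °C → rt
Reagents that add atoms: none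
Why: Buffered fluoride cleaves the two tert-butyldimethylsilyl and two triethylsilyl ethers while the allylic acetate and the triene are left intact.

Step 20
Reactants: 35 the tetraol
Product: 36 CNP0205332.1 (target)
Conditions: MnO2, CH2Cl2, rt
Reagents that add atoms: none
Why: MnO2 oxidises only the allylic primary alcohol, giving the Z-enal without change of alkene geometry, while the saturated primary, secondary and tertiary hydroxyls are not touched.

**Compound list**

1 | 4-[(tert-butyldimethylsilyl)oxy]butanal | O=CCCCO[Si](C)(C)C(C)(C)C | starting material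
2 | 1-(triphenyl-λ5-phosphanylidene)propan-2-one | CC(=O)C=P(c1ccccc1)(c1ccccc1)c1ccccc1 | starting material
3 | (3E)-7-[(tert-butyldimethylsilyl)oxy]hept-3-en-2-one | CC(=O)/C=C/CCCO[Si](C)(C)C(C)(C)C | intermediate
4 | (3Z)-7-[(tert-butyldimethylsilyl)oxy]-3-iodohept-3-en-2-one | CC(=O)/C(I)=C/CCCO[Si](C)(C)C(C)(C)C | intermediate
5 | tributyl(ethenyl)stannane | C=C[Sn](CCCC)(CCCC)CCCC | starting material
6 | (3E)-7-[(tert-butyldimethylsilyl)oxy]-3-ethenylhept-3-en-2-one | CC(=O)/C(C=C)=C/CCCO[Si](C)(C)C(C)(C)C | intermediate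
7 | tert-butyl 3-oxobutanoate | CC(=O)CC(=O)OC(C)(C)C | starting material
8 | tert-butyl 2-acetyl-3-{3-[(tert-butyldimethylsilyl)oxy]propyl}-4-ethenyl-5-oxohexanoate (open-chain Michael adduct, defined at C-3 only) | CC(=O)C(C(=O)OC(C)(C)C)[C@H](CCCO[Si](C)(C)C(C)(C)C)C(C=C)C(C)=O | intermediate
9 | tert-butyl (1R,2S,6S)-3-acetyl-6-hydroxy-6-methyl-2-{3-[(tert-butyldimethylsilyl)oxy]propyl}cyclohex-3-ene-1-carboxylate | CC(=O)C1=CC[C@](C)(O)[C@H](C(=O)OC(C)(C)C)[C@@H]1CCCO[Si](C)(C)C(C)(C)C | intermediate
10 | dilithium salt of the exocyclic enolate and tertiary alkoxide derived from 9 | C/C([O-])=C1\CC[C@](C)([O-])[C@H](C(=O)OC(C)(C)C)[C@@H]1CCCO[Si](C)(C)C(C)(C)C.[Li+].[Li+] | intermediate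
11 | tert-butyl 2-hydroxy-2-methyl-6-{3-[(tert-butyldimethylsilyl)oxy]propyl}-5-[(Z)-1-(trifluoromethanesulfonyloxy)ethylidene]cyclohexane-1-carboxylate | C/C(OS(=O)(=O)C(F)(F)F)=C1\CC[C@](C)(O)[C@H](C(=O)OC(C)(C)C)[C@@H]1CCCO[Si](C)(C)C(C)(C)C | intermediate
12 | 3-bromoprop-1-ene | C=CCBr | starting material
13 | lithium alkoxide of the C-allylated hydroxy ester | C/C(OS(=O)(=O)C(F)(F)F)=C1\CC[C@](C)([O-])[C@](CC=C)(C(=O)OC(C)(C)C)[C@@H]1CCCO[Si](C)(C)C(C)(C)C.[Li+] | intermediate
14 | tert-butyl 1-allyl-2-methyl-2-(triethylsilyloxy)-6-{3-[(tert-butyldimethylsilyl)oxy]propyl}-5-[(Z)-1-(trifluoromethanesulfonyloxy)ethylidene]cyclohexane-1-carboxylate | C/C(OS(=O)(=O)C(F)(F)F)=C1\CC[C@](C)(O[Si](CC)(CC)CC)[C@](CC=C)(C(=O)OC(C)(C)C)[C@@H]1CCCO[Si](C)(C)C(C)(C)C | intermediate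
15 | methyl (2Z)-2-{3-allyl-3-(tert-butoxycarbonyl)-4-methyl-4-(triethylsilyloxy)-2-{3-[(tert-butyldimethylsilyl)oxy]propyl}cyclohexylidene}propanoate | C/C(C(=O)OC)=C1\CC[C@](C)(O[Si](CC)(CC)CC)[C@](CC=C)(C(=O)OC(C)(C)C)[C@@H]1CCCO[Si](C)(C)C(C)(C)C | intermediate
16 | (2Z)-2-{3-allyl-3-(hydroxymethyl)-4-methyl-4-(triethylsilyloxy)-2-{3-[(tert-butyldimethylsilyl)oxy]propyl}cyclohexylidene}propan-1-ol | C/C(CO)=C1\CC[C@](C)(O[Si](CC)(CC)CC)[C@](CC=C)(CO)[C@@H]1CCCO[Si](C)(C)C(C)(C)C | intermediate
17 | allylic mono(tert-butyldimethylsilyl) ether of 16 | C/C(CO[Si](C)(C)C(C)(C)C)=C1\CC[C@](C)(O[Si](CC)(CC)CC)[C@](CC=C)(CO)[C@@H]1CCCO[Si](C)(C)C(C)(C)C | intermediate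
18 | 1-allyl-2-methyl-2-(triethylsilyloxy)-6-{3-[(tert-butyldimethylsilyl)oxy]propyl}-5-[(Z)-1-[(tert-butyldimethylsilyl)oxy]propan-2-ylidene]cyclohexane-1-carbaldehyde | C/C(CO[Si](C)(C)C(C)(C)C)=C1\CC[C@](C)(O[Si](CC)(CC)CC)[C@](CC=C)(C=O)[C@@H]1CCCO[Si](C)(C)C(C)(C)C | intermediate
19 | but-3-en-2-one | C=CC(C)=O | starting material
20 | enone aldehyde: 18 with (2E)-4-oxopent-2-en-1-yl in place of allyl | C/C(CO[Si](C)(C)C(C)(C)C)=C1\CC[C@](C)(O[Si](CC)(CC)CC)[C@](C/C=C/C(C)=O)(C=O)[C@@H]1CCCO[Si](C)(C)C(C)(C)C | intermediate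
21 | copper Z-enolate from conjugate reduction of 20 (phosphine ligands omitted) | C/C(CO[Si](C)(C)C(C)(C)C)=C1\CC[C@](C)(O[Si](CC)(CC)CC)[C@](CC/C=C(/C)O[Cu])(C=O)[C@@H]1CCCO[Si](C)(C)C(C)(C)C | intermediate
22 | 1-{1-hydroxy-6-methyl-6-(triethylsilyloxy)-10-{3-[(tert-butyldimethylsilyl)oxy]propyl}-9-[(Z)-1-[(tert-butyldimethylsilyl)oxy]propan-2-ylidene]spiro[4.5]decan-2-yl}ethan-1-one | CC(=O)[C@@H]1CC[C@]2([C@H](CCCO[Si](C)(C)C(C)(C)C)/C(=C(/C)CO[Si](C)(C)C(C)(C)C)CC[C@]2(C)O[Si](CC)(CC)CC)[C@@H]1O | intermediate
23 | triethylsilyl ether of 22 at the secondary hydroxyl | CC(=O)[C@@H]1CC[C@]2([C@H](CCCO[Si](C)(C)C(C)(C)C)/C(=C(/C)CO[Si](C)(C)C(C)(C)C)CC[C@]2(C)O[Si](CC)(CC)CC)[C@@H]1O[Si](CC)(CC)CC | intermediate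
24 | potassium enolate of 23 (methyl side) | C=C([O-])[C@@H]1CC[C@]2([C@H](CCCO[Si](C)(C)C(C)(C)C)/C(=C(/C)CO[Si](C)(C)C(C)(C)C)CC[C@]2(C)O[Si](CC)(CC)CC)[C@@H]1O[Si](CC)(CC)CC.[K+] | intermediate
25 | 1-(spiro[4.5]decan-2-yl)ethenyl trifluoromethanesulfonate derived from 23 | C=C(OS(=O)(=O)C(F)(F)F)[C@@H]1CC[C@]2([C@H](CCCO[Si](C)(C)C(C)(C)C)/C(=C(/C)CO[Si](C)(C)C(C)(C)C)CC[C@]2(C)O[Si](CC)(CC)CC)[C@@H]1O[Si](CC)(CC)CC | intermediate
26 | 5-bromo-2-methylpent-2-ene | CC(C)=CCCBr | starting material
27 | prop-2-yn-1-ol | C#CCO | starting material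
28 | (4-methylpent-3-en-1-yl)magnesium bromide | CC(C)=CCC[Mg]Br | intermediate
29 | chelated (Z)-alkenylmagnesium alkoxide | CC(C)=CCC/C(CO[Mg]Br)=C/[Mg]Br | intermediate
30 | (2Z)-3-iodo-2-(4-methylpent-3-en-1-yl)prop-2-en-1-ol | OC/C(CCC=C(C)C)=C\I | intermediate
31 | (E)-1,2-bis(tributylstannyl)ethene | CCCC[Sn](CCCC)(CCCC)/C=C/[Sn](CCCC)(CCCC)CCCC | starting material
32 | (2Z,4E)-2-(4-methylpent-3-en-1-yl)-5-(tributylstannyl)penta-2,4-dien-1-ol | OC/C(CCC=C(C)C)=C\C=C\[Sn](CCCC)(CCCC)CCCC | intermediate
33 | silyl-protected trienol (free side-chain CH2OH) | C=C(/C=C/C=C(/CCC=C(C)C)CO)[C@@H]1CC[C@]2([C@H](CCCO[Si](C)(C)C(C)(C)C)/C(=C(/C)CO[Si](C)(C)C(C)(C)C)CC[C@]2(C)O[Si](CC)(CC)CC)[C@@H]1O[Si](CC)(CC)CC | intermediate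
34 | acetate of 33 | C=C(/C=C/C=C(/CCC=C(C)C)COC(C)=O)[C@@H]1CC[C@]2([C@H](CCCO[Si](C)(C)C(C)(C)C)/C(=C(/C)CO[Si](C)(C)C(C)(C)C)CC[C@]2(C)O[Si](CC)(CC)CC)[C@@H]1O[Si](CC)(CC)CC | intermediate
35 | tetraol (allylic alcohol in place of the aldehyde of the target) | C=C(/C=C/C=C(/CCC=C(C)C)COC(C)=O)[C@@H]1CC[C@]2([C@H](CCCO)/C(=C(/C)CO)CC[C@]2(C)O)[C@@H]1O | intermediate
36 | CNP0205332.1 | C=C(/C=C/C=C(/CCC=C(C)C)COC(C)=O)[C@@H]1CC[C@]2([C@H](CCCO)/C(=C(/C)C=O)CC[C@]2(C)O)[C@@H]1O | target

**Step count.** 20 steps in total. The longest linear sequence is 18 steps (steps 1–14 and 17–20); steps 15–16 make the side-chain stannane.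

**Steps most likely to fail**

Step 4. The cascade may stall at iminium formation with the α-branched enone, or the ring may close through the acetyl methyl group (Robinson mode) and dehydrate.

Step 12. Hydride may add to the aldehyde instead of the enone, or the enolate may attack the wrong face of the aldehyde. The fallback sets the two centres separately; it sets out from 20 and returns at 22. A phosphine-catalysed intramolecular Morita–Baylis–Hillman reaction (PMe3, t-BuOH/THF) would create only the carbinol centre and give the cyclopentenol enone F4. Conjugate reduction (LiB(s-Bu)3H, THF, −78 °C) with kinetic protonation of the enolate anti to the neighbouring oxygen substituent would then set the acetyl-bearing carbon and give 22.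

Step 6. Deprotonation of the congested ester α-CH may be incomplete, or the lithium alkoxide may undergo retro-aldol cleavage. The fallback builds the quaternary carbon in the annulation itself; it sets out from 6 and returns at 14. tert-Butyl 2-acetylpent-4-enoate F1 (from 7 and 12, K2CO3, acetone) would replace 7 under the conditions of step 4 and give the C-allylated cyclohexenyl ketone F2, its epimer at the quaternary carbon being removed by chromatography. The conditions of step 5 would give the hydroxy enol triflate F3, and Et3SiOTf/2,6-lutidine would return to 14.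

Further compounds
F1 | step 6 | tert-butyl 2-acetylpent-4-enoate | CC(=O)C(CC=C)C(=O)OC(C)(C)C
F2 | step 6 | tert-butyl 1-allyl-3-acetyl-6-hydroxy-6-methyl-2-{3-[(tert-butyldimethylsilyl)oxy]propyl}cyclohex-3-ene-1-carboxylate (allyl trans to chain and hydroxyl) | CC(=O)C1=CC[C@](C)(O)[C@](CC=C)(C(=O)OC(C)(C)C)[C@@H]1CCCO[Si](C)(C)C(C)(C)C
F3 | step 6 | tert-butyl 1-allyl-2-hydroxy-2-methyl-6-{3-[(tert-butyldimethylsilyl)oxy]propyl}-5-[(Z)-1-(trifluoromethanesulfonyloxy)ethylidene]cyclohexane-1-carboxylate | C/C(OS(=O)(=O)C(F)(F)F)=C1\CC[C@](C)(O)[C@](CC=C)(C(=O)OC(C)(C)C)[C@@H]1CCCO[Si](C)(C)C(C)(C)C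
F4 | step 12 | 1-{1-hydroxy-6-methyl-6-(triethylsilyloxy)-10-{3-[(tert-butyldimethylsilyl)oxy]propyl}-9-[(Z)-1-[(tert-butyldimethylsilyl)oxy]propan-2-ylidene]spiro[4.5]dec-2-en-2-yl}ethan-1-one | CC(=O)C1=CC[C@]2([C@H](CCCO[Si](C)(C)C(C)(C)C)/C(=C(/C)CO[Si](C)(C)C(C)(C)C)CC[C@]2(C)O[Si](CC)(CC)CC)[C@@H]1O
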